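**Retrosynthetic overview**

1. The target has ring A (2-hydroxy-5-methoxy-6-methyl-1,4-benzoquinone) and ring B (2,5-dihydroxy-6-methyl-1,4-benzoquinone) joined through C3 of each ring by a (CH2)13 tether. It is disconnected to the symmetrical bis(2-hydroxy-5-methoxy-6-methylquinone) by hydrolysis of one of its two equivalent OCH3 groups.
2. The strategy rests on this feature: in each ring the CH3 carbon lies para to the tether carbon and between two oxygen-bearing carbons. Each ring is therefore a 5-alkyl-2-methylresorcinol core oxidised at the two ring carbons that flank the tether. The bis(quinone) thus comes from the bis(3-methoxy-2-methyl-5-alkylphenol) by para-oxidation and hydroxylation of the one remaining ring C–H.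
3. Both benzene rings arise in one two-directional benzannulation. At each end a 3-alkylcyclobut-2-enone takes up one molecule of 1-methoxypropyne between its C1 (C=O) and C2 (=CH); the alkyne carbons become C(CH3) and C(OCH3), and the ring is closed by re-forming the C1–C4 bond.
4. The bis(cyclobutenone) comes from heptadeca-1,16-diyne and two equivalents of dichloroketene ([2+2], then zinc dechlorination). The diyne comes from tridecanedioic acid (diol, dibromide, double acetylide alkylation), and 1-methoxypropyne from chloroacetaldehyde dimethyl acetal.
5. Ring order: the two four-membered rings together (step 4), then the two six-membered rings together (step 7); no other ring is built.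

Key step: step 7

Remark: the target has no stereocentre; ring B is taken as the 2,5-dihydroxy-1,4-quinone tautomer of the given SMILES, and BH3·SMe2, lithium acetylide–ethylenediamine complex and (KSO3)2NO are assumed to be purchased.

**Route**

Step 1
Reactants: 1 tridecanedioic acid
Product: 2 tridecane-1,13-diol
Conditions: BH3·SMe2, THF, 0 °C to rt; MeOH quench
Reagents that add atoms: none
Why: Borane reduction of a carboxylic acid: both CO2H groups are reduced through acyloxyboranes to the primary alcohols, and nothing else in 1 can react.

Step 2
Reactants: 2 tridecane-1,13-diol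
Product: 3 1,13-dibromotridecane
Conditions: 48% HBr (aq, excess), conc. H2SO4, reflux
Reagents that add atoms: hydrogen bromide, Br
Why: Nucleophilic substitution (SN2) of the protonated primary hydroxyl groups by bromide, the standard HBr/H2SO4 conversion of an α,ω-diol into the dibromide.

Step 3
Reactants: 3 1,13-dibromotridecane
Product: 4 heptadeca-1,16-diyne
Conditions: LiC≡CH·H2NCH2CH2NH2 (excess), DMSO, 10 °C to rt
Reagents that add atoms: lithium acetylide–ethylenediamine complex, [Li+].[C-]#C.NCCN
Why: Double SN2 alkylation of lithium acetylide by the unhindered primary bromides in DMSO, which puts a terminal ethynyl group on each end and leaves thirteen CH2 groups between the two alkynes.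

Step 4
Reactants: 4 heptadeca-1,16-diyne; 5 trichloroacetyl chloride
Product: 6 3,3'-(tridecane-1,13-diyl)bis(4,4-dichlorocyclobut-2-en-1-one)
Conditions: 5 (3 equiv, slow addition), Zn–Cu couple (excess), Et2O/DME, rt to reflux
Reagents that add atoms: trichloroacetyl chloride 5 (second equivalent; one dichloroketene unit enters at each alkyne), ClC(=O)C(Cl)(Cl)Cl
Why: Ketene–alkyne [2+2] cycloaddition: each molecule of 5 is dechlorinated by zinc to dichloroketene in the flask, and one dichloroketene adds to each of the two terminal alkynes (two equivalents of 5 are consumed per molecule of 4) with the terminal CH carbon bonding to the ketene carbonyl carbon, which gives the 3-alkyl-4,4-dichlorocyclobutenone regiochemistry, while DME ties up ZnCl2 and so prevents allylic chloride migration.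

Step 5
Reactants: 6 3,3'-(tridecane-1,13-diyl)bis(4,4-dichlorocyclobut-2-en-1-one)
Product: 7 3,3'-(tridecane-1,13-diyl)bis(cyclobut-2-en-1-one)
Conditions: Zn dust, AcOH, TMEDA, EtOH, 0 °C to rt
Reagents that add atoms: none
Why: Reductive dehalogenation of the α,α-dichloroketones by zinc (zinc dienolates protonated by acetic acid), with TMEDA buffering the medium so that the strained, acid- and base-sensitive cyclobutenones survive.

Step 6
Reactants: 8 chloroacetaldehyde dimethyl acetal
Product: 10 1-methoxyprop-1-yne, via sodium methoxyethynide 9 (not isolated)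
Conditions: NaNH2 (3 equiv), liq. NH3, −33 °C; then CH3I, −40 °C to rt; distillation
Reagents that add atoms: methyl iodide, CI
Why: Twofold base-induced elimination (HCl, then CH3OH) from the chloroacetal by NaNH2 gives sodium methoxyacetylide 9, whose acetylide carbon is methylated by CH3I in an SN2 alkylation.

Step 7
Reactants: 7 3,3'-(tridecane-1,13-diyl)bis(cyclobut-2-en-1-one); 10 1-methoxyprop-1-yne
Product: 15 5,5'-(tridecane-1,13-diyl)bis(3-methoxy-2-methylphenol), via bis(vinylketene) 11 (not isolated), via bis(4-vinylcyclobutenone) 12 (not isolated), via bis(dienylketene) 13 (not isolated), via bis(cyclohexa-2,4-dienone) 14 (not isolated)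
Conditions: 10 (5 equiv), toluene, sealed tube, 80 °C then 110 °C; then K2CO3, MeOH, rt
Reagents that add atoms: 1-methoxyprop-1-yne 10 (second equivalent; one alkyne enters at each cyclobutenone), CC#COC
Why: Each cyclobutenone undergoes thermal 4π electrocyclic opening (cleaving C1–C4) to a vinylketene, whose ketene C=C adds one molecule of the ynol ether in a regioselective [2+2] cycloaddition to give a 4-vinylcyclobutenone; a second 4π opening (cleaving the original C1–C2 bond) gives a dienylketene, which closes by thermal disrotatory 6π electrocyclisation between the ketene carbon C1 and the terminal vinyl carbon C4 and then tautomerises to the phenol. This is the Danheiser benzannulation, known for 3-alkylcyclobutenones with alkoxyalkynes, and here it operates twice in one molecule, consuming two equivalents of 10. Each benzene ring is closed by the 6π electrocyclisation, the alkyne carbons becoming C2 (CH3) and C3 (OCH3) of the phenol, the former ring CH becoming C4, the tether carbon C5 and the former CH2 C6. No stereocentre is formed. The selectivity needed is regiochemical, and it is secured by the polarisation of the ynol ether: its nucleophilic CH3-bearing carbon bonds to the electrophilic ketene carbon C1, which places CH3 between the two oxygens and para to the tether. The saturated tether keeps the two ends independent, and the excess of 10 outcompetes ketene dimerisation and acylation of the product phenol by vinylketene (any aryl ester that still forms is cleaved in the K2CO3/MeOH treatment).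

Step 8
Reactants: 15 5,5'-(tridecane-1,13-diyl)bis(3-methoxy-2-methylphenol)
Product: 16 5,5'-(tridecane-1,13-diyl)bis(3-methoxy-2-methylcyclohexa-2,5-diene-1,4-dione)
Conditions: (KSO3)2NO (excess), KH2PO4 (aq), n-Bu4NHSO4 (cat.), CH2Cl2/H2O, rt
Reagents that add atoms: potassium nitrosodisulfonate (KSO3)2NO, [K+].[K+].[O-]S(=O)(=O)N([O])S(=O)(=O)[O-]
Why: Teuber oxidation: the nitrosodisulfonate radical abstracts the phenolic hydrogen and a second equivalent couples at the free para carbon C4, loss of imidodisulfonate giving the 1,4-quinone, while the single free ortho position does not compete with the free para position and the methyl ether and tether are inert.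

Step 9
Reactants: 16 5,5'-(tridecane-1,13-diyl)bis(3-methoxy-2-methylcyclohexa-2,5-diene-1,4-dione)
Product: 17 1,1'-(tridecane-1,13-diyl)bis(3-methoxy-4-methyl-7-oxabicyclo[4.1.0]hept-3-ene-2,5-dione), each epoxide cis-fused, mixture of meso and racemic diastereomers
Conditions: 30% H2O2, Na2CO3, THF/H2O, 0 °C
Reagents that add atoms: hydrogen peroxide, OO
Why: Weitz–Scheffer nucleophilic epoxidation: hydroperoxide anion adds to the ring CH of the alkyl-substituted C=C, which is more electrophilic and less hindered than the fully substituted, donor-bearing C(OCH3)=C(CH3) bond, and ring closure gives the necessarily cis-fused epoxide; the relative configuration between the two distant rings is not controlled and does not matter because all four stereocentres are removed in step 10.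

Step 10
Reactants: 17 1,1'-(tridecane-1,13-diyl)bis(3-methoxy-4-methyl-7-oxabicyclo[4.1.0]hept-3-ene-2,5-dione)
Product: 18 3,3'-(tridecane-1,13-diyl)bis(2-hydroxy-5-methoxy-6-methylcyclohexa-2,5-diene-1,4-dione)
Conditions: conc. H2SO4, CH2Cl2 (two-phase), 0 °C, short contact; then ice-water
Reagents that add atoms: none
Why: Acid-catalysed isomerisation of a 2,3-epoxy-1,4-dione to a 2-hydroxy-1,4-quinone: the protonated epoxide opens at the tertiary, tether-bearing carbon and loss of the ring CH proton leaves the oxygen on the former CH carbon as the enolic OH, a transformation known for 2-alkylquinone epoxides that carry one ring hydrogen.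

Step 11
Reactants: 18 3,3'-(tridecane-1,13-diyl)bis(2-hydroxy-5-methoxy-6-methylcyclohexa-2,5-diene-1,4-dione)
Product: 19 2-hydroxy-3-[13-(2,5-dihydroxy-4-methyl-3,6-dioxocyclohexa-1,4-dien-1-yl)tridecyl]-5-methoxy-6-methylcyclohexa-2,5-diene-1,4-dione (CNP0107579.0)
Conditions: dilute NaOH (aq), THF, rt, N2, stopped at partial conversion; then dilute HCl; recovered 18 recycled
Reagents that add atoms: sodium hydroxide, [Na+].[OH-]
Why: Saponification of a vinylogous methyl ester by addition–elimination of hydroxide at the OCH3-bearing ring carbon; the two rings are insulated by the tether and react independently, so the reaction is stopped early, 19 is separated from recovered 18 and from doubly hydrolysed material, and alcohol cosolvents are left out to prevent alkoxy exchange.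

**Compound list**

1 | tridecanedioic acid | OC(=O)CCCCCCCCCCCC(=O)O | starting material
2 | tridecane-1,13-diol | OCCCCCCCCCCCCCO | intermediate
3 | 1,13-dibromotridecane | BrCCCCCCCCCCCCCBr | intermediate
4 | heptadeca-1,16-diyne | C#CCCCCCCCCCCCCCC#C | intermediate
5 | trichloroacetyl chloride | ClC(=O)C(Cl)(Cl)Cl | starting material
6 | 3,3'-(tridecane-1,13-diyl)bis(4,4-dichlorocyclobut-2-en-1-one) | O=C1C=C(CCCCCCCCCCCCCC2=CC(=O)C2(Cl)Cl)C1(Cl)Cl | intermediate
7 | 3,3'-(tridecane-1,13-diyl)bis(cyclobut-2-en-1-one) | O=C1C=C(C1)CCCCCCCCCCCCCC2=CC(=O)C2 | intermediate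
8 | chloroacetaldehyde dimethyl acetal (2-chloro-1,1-dimethoxyethane) | COC(CCl)OC | starting material
9 | sodium methoxyethynide (not isolated) | COC#[C-].[Na+] | intermediate
10 | 1-methoxyprop-1-yne | CC#COC | intermediate
11 | bis(vinylketene): 3,17-dimethylidenenonadeca-1,18-diene-1,19-dione (not isolated; both ends drawn at the same stage) | O=C=CC(=C)CCCCCCCCCCCCCC(=C)C=C=O | intermediate
12 | bis(4-vinylcyclobutenone): 4,4'-(heptadeca-1,16-diene-2,16-diyl)bis(3-methoxy-2-methylcyclobut-2-en-1-one) (not isolated; mixture of stereoisomers) | CC1=C(OC)C(C(=C)CCCCCCCCCCCCCC(=C)C2C(OC)=C(C)C2=O)C1=O | intermediate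
13 | bis(dienylketene): (3E,20E)-3,21-dimethoxy-2,22-dimethyl-5,19-dimethylidenetricosa-1,3,20,22-tetraene-1,23-dione (not isolated; ketene and vinyl groups cis) | O=C=C(C)/C(OC)=C\C(=C)CCCCCCCCCCCCCC(=C)/C=C(OC)\C(C)=C=O | intermediate
14 | bis(cyclohexa-2,4-dienone): 5,5'-(tridecane-1,13-diyl)bis(3-methoxy-2-methylcyclohexa-2,4-dien-1-one) (not isolated) | COC1=C(C)C(=O)CC(CCCCCCCCCCCCCC2=CC(OC)=C(C)C(=O)C2)=C1 | intermediate
15 | 5,5'-(tridecane-1,13-diyl)bis(3-methoxy-2-methylphenol) | COc1cc(CCCCCCCCCCCCCc2cc(O)c(C)c(OC)c2)cc(O)c1C | intermediate
16 | 5,5'-(tridecane-1,13-diyl)bis(3-methoxy-2-methylcyclohexa-2,5-diene-1,4-dione) | COC1=C(C)C(=O)C=C(CCCCCCCCCCCCCC2=CC(=O)C(C)=C(OC)C2=O)C1=O | intermediate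
17 | 1,1'-(tridecane-1,13-diyl)bis(3-methoxy-4-methyl-7-oxabicyclo[4.1.0]hept-3-ene-2,5-dione), cis-fused epoxides, mixture of meso and racemic diastereomers (configuration left undefined) | COC1=C(C)C(=O)C2OC2(CCCCCCCCCCCCCC34OC3C(=O)C(C)=C(OC)C4=O)C1=O | intermediate
18 | 3,3'-(tridecane-1,13-diyl)bis(2-hydroxy-5-methoxy-6-methylcyclohexa-2,5-diene-1,4-dione) | COC1=C(C)C(=O)C(O)=C(CCCCCCCCCCCCCC2=C(O)C(=O)C(C)=C(OC)C2=O)C1=O | intermediate
19 | 2-hydroxy-3-[13-(2,5-dihydroxy-4-methyl-3,6-dioxocyclohexa-1,4-dien-1-yl)tridecyl]-5-methoxy-6-methylcyclohexa-2,5-diene-1,4-dione (CNP0107579.0; no stereocentre) | COC1=C(C)C(=O)C(O)=C(CCCCCCCCCCCCCC2=C(O)C(=O)C(C)=C(O)C2=O)C1=O | target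

**Totals**

Total step count: 11. Longest linear sequence: 10 steps (steps 1, 2, 3, 4, 5, 7, 8, 9, 10, 11 from tridecanedioic acid); step 6 is a one-step side branch.

**Steps most likely to fail**

Step 7 (key benzannulation). Four pericyclic events must run cleanly at each of two ends. The cascade may stall after one end has reacted, the vinylketene may dimerise or acylate product phenol, or the volatile ynol ether may oligomerise before it is consumed. The fallback leaves the pericyclic construction and sets out from 3. The known aryl bromide 5-bromo-1,3-dimethoxy-2-methylbenzene F1 is converted with Mg in THF into (3,5-dimethoxy-4-methylphenyl)magnesium bromide F2. F2 is coupled twice with 3 under Li2CuCl4 catalysis (copper-catalysed Grignard–alkyl bromide coupling) to give 1,13-bis(3,5-dimethoxy-4-methylphenyl)tridecane F3. NaSEt in DMF at 140 °C then cleaves one of the two equivalent methyl ethers of each ring; the phenoxide formed shuts off the second cleavage in that ring. This returns to the route at 15.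

Step 10 (epoxide-to-hydroxyquinone isomerisation, together with the epoxidation feeding it). The α-keto carbocation may undergo acyl migration with ring contraction, the strong acid may cleave the vinylogous methyl ester, or hydroperoxide may already displace OCH3 in step 9. The fallback replaces oxygen transfer by halogenation and substitution and sets out from 16. Br2 in CH2Cl2 adds across the alkyl-substituted C=C and Et3N eliminates HBr, giving 3,3'-(tridecane-1,13-diyl)bis(2-bromo-5-methoxy-6-methylcyclohexa-2,5-diene-1,4-dione) F4. Cold dilute aqueous NaOH in THF displaces bromide by addition–elimination, bromide being the better leaving group on the more electrophilic carbon. Acidification returns to the route at 18.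

Step 11 (mono-hydrolysis). The two rings react independently, so over-hydrolysis of the second ring accompanies the desired reaction, the hydroxyquinones may degrade in aerated alkali, and three closely related acidic quinones must be separated. The fallback moves the desymmetrisation to the robust arene stage and sets out from 15. A limited amount of BBr3 (CH2Cl2, −78 to 0 °C) cleaves one aryl methyl ether, and 5-[13-(3-hydroxy-5-methoxy-4-methylphenyl)tridecyl]-2-methylbenzene-1,3-diol F5 is separated from recovered 15. Oxidation of both rings with (KSO3)2NO, the resorcinol ring giving a hydroxyquinone, yields 3-hydroxy-5-[13-(5-methoxy-4-methyl-3,6-dioxocyclohexa-1,4-dien-1-yl)tridecyl]-2-methylcyclohexa-2,5-diene-1,4-dione F6. Nucleophilic epoxidation of both alkyl-substituted C=C bonds with NaBO3·4H2O in aqueous THF gives 3-hydroxy-1-[13-(3-methoxy-4-methyl-2,5-dioxo-7-oxabicyclo[4.1.0]hept-3-en-1-yl)tridecyl]-4-methyl-7-oxabicyclo[4.1.0]hept-3-ene-2,5-dione F7. The acid isomerisation of step 10 then returns directly to 19 without any partial reaction on the quinones.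

Further compounds
F1 | step 7 | 5-bromo-1,3-dimethoxy-2-methylbenzene | COc1cc(Br)cc(OC)c1C
F2 | step 7 | (3,5-dimethoxy-4-methylphenyl)magnesium bromide | COc1cc([Mg]Br)cc(OC)c1C
F3 | step 7 | 1,13-bis(3,5-dimethoxy-4-methylphenyl)tridecane | COc1cc(CCCCCCCCCCCCCc2cc(OC)c(C)c(OC)c2)cc(OC)c1C
F4 | step 10 | 3,3'-(tridecane-1,13-diyl)bis(2-bromo-5-methoxy-6-methylcyclohexa-2,5-diene-1,4-dione) | COC1=C(C)C(=O)C(Br)=C(CCCCCCCCCCCCCC2=C(Br)C(=O)C(C)=C(OC)C2=O)C1=O
F5 | step 11 | 5-[13-(3-hydroxy-5-methoxy-4-methylphenyl)tridecyl]-2-methylbenzene-1,3-diol | COc1cc(CCCCCCCCCCCCCc2cc(O)c(C)c(O)c2)cc(O)c1C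
F6 | step 11 | 3-hydroxy-5-[13-(5-methoxy-4-methyl-3,6-dioxocyclohexa-1,4-dien-1-yl)tridecyl]-2-methylcyclohexa-2,5-diene-1,4-dione | COC1=C(C)C(=O)C=C(CCCCCCCCCCCCCC2=CC(=O)C(C)=C(O)C2=O)C1=O
F7 | step 11 | 3-hydroxy-1-[13-(3-methoxy-4-methyl-2,5-dioxo-7-oxabicyclo[4.1.0]hept-3-en-1-yl)tridecyl]-4-methyl-7-oxabicyclo[4.1.0]hept-3-ene-2,5-dione (mixture of diastereomers) | COC1=C(C)C(=O)C2OC2(CCCCCCCCCCCCCC34OC3C(=O)C(C)=C(O)C4=O)C1=O
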